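## Structural features

The target is a C2-symmetric head-to-head dimer of a lindenane-type sesquiterpene lactone (lindenane numbering, primed atoms for the second half). Two identical 3/5/6/5 tetracycles are joined by the C9–C9' and C8–C8' bonds of a central cyclobutane (a 6-4-6 core); each half is bonded on the face of ring B opposite its C14 methyl group, and the two halves lie anti across the four-membered ring. In each half, ring A is a bicyclo[3.1.0]hexane: the cyclopropane C1–C2–C3 is cis-fused to the cyclopentane C1–C3–C4–C5–C10, which carries the exocyclic C4=C15 methylene and is trans-fused through C5–C10 to ring B (C5 to C10). An α-methyl butenolide (C7=C11, C12=O, O–C8) is fused at C7–C8, so C8 is a quaternary, oxygen-bearing carbon shared by ring B, the lactone and the cyclobutane. Each half has six stereocentres: C3, C1, C10, C9 and C8 form an unbroken chain and C5 adjoins C10; the cyclopropane CH2 (C2) is syn to C14 and H5 is anti to it. Fragile groups are the vinylcyclopropane (acid), C5–H whenever C4 is a carbonyl (epimerisation towards the cis-fused ketone), bicyclo[3.1.0]hex-3-en-2-one intermediates (acid- or heat-induced rearrangement to phenols), and the enol-lactone diene of the monomer (base, nucleophiles, light). The real difficulty is the congested ring A (quaternary C10 beside the cyclopropane, a trans 5/6 junction next to a C4 carbonyl) and the need for one absolute configuration so that dimerisation gives a single C2-symmetric product. The key step exploits the atom pattern of ring A: C4 lies between C5 and the cyclopropane carbon C3, while C10 is bonded to the other cyclopropane carbon C1. This is a carbonyl carbon (C4) set between an alkyne (C5≡C10) and the double bond of a three-membered ring (C1=C3, with C2 as its CH2).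

## Logic of the disconnections

**24 ⇒ 23 + 23.** The cyclobutane bonds C9–C9' and C8–C8' are cut. Both halves are the same molecule, and in 23 the C8=C9 bond is the terminus of a dienolide chromophore that can be excited selectively. The cut halves the molecule and removes four stereocentres, two of them quaternary. The forward step must be head-to-head, must use the α face of each molecule, must place the halves anti, and needs enantiopure 23, since a racemate would also give heterochiral dimers.

**23 ⇒ 19 + 20.** The C7–C11 bond and the lactone C–O bond at C8 are cut, which removes the three lactone carbons as 20 and leaves a C8 ketone. An aldol addition followed by dehydration and enol-lactonisation sets up C7=C11 and C8=C9 at the correct oxidation level without a separate oxidation. The forward step must enolise 19 towards C7 and not C9, and the acid step must spare the vinylcyclopropane.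

**19 ⇒ 15 (through 18, 17 and 16).** No ring bond is cut: the C4=C15 methylene is traded for a C4 ketone and the C8 carbonyl for a C7=C8 alkene. The alkene has no intrinsic bias between C7 and C8, but the rigid trans-fused ring has: anti, diaxial opening of an α-face halonium ion places oxygen on C8. The alkene must be functionalised while C4 is still a ketone, because an exocyclic methylene beside the cyclopropane would not survive the electrophile. C4 must be methylenated before the C8 ketone is released, so that only one ketone is present at the olefination and at the aldol step. The demands are face selectivity and no epimerisation at C5 while C4 is a ketone.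

**15 ⇒ 14.** The C7=C8 bond is cut (metathesis transform), opening ring B to two allyl groups: C6–C7 on C5 and C9–C8 on C10. A two-carbon vinyl group on C10 would pair with the C5 allyl group to close a cyclopentene (C9 joined to C7), so the C10 substituent must be a three-carbon allyl group. The gain is a bicyclic compound carrying all four ring A stereocentres. The demand is that the two allyl groups are trans.

**14 ⇒ 11 + 12 (through 13).** The C9–C10 bond is cut (conjugate addition transform), and C5–H is traced to protonation of the resulting enol derivative. In a bicyclo[3.1.0]hexenone the face anti to the cyclopropane CH2 is the open one, so the group added last ends up anti to C2; C9 must therefore come after C14. The cut removes the quaternary centre and C5 together. The forward step needs 1,4- rather than 1,2-addition at a tetrasubstituted enone, anti attack at C10, and protonation of C5 from the same face.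

**11 ⇒ 8 (through 10 and 9).** The C10–C14 bond is cut. The methyl group is placed on the β-carbon by addition–elimination, which needs a leaving group on C10; it is brought in by conjugate addition of a sulfur nucleophile and oxidation at sulfur. The shorter alternative (methyl addition, then dehydrogenation of the ketone) would have to choose between H10 and the doubly activated C6 hydrogens of the allyl group. Oxidation at sulfur can only return the double bond to C5=C10. The demand is ionic addition of the thiol to the enone and not radical addition to the allyl group.

**8 ⇒ 6 (through 7).** No skeletal bond is cut; the single enantiomer is traced to the racemate through covalent diastereomers. Both cycloaddition partners are achiral, and the small-ring alkene is usable only cold, which rules out the heated, ligand-modified cobalt complexes that induce asymmetry with robust alkenes. Resolving directly after the key step wastes the least material. The demands are face-selective 1,2-addition, separable diastereomers and clean thermal release.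

**6 ⇒ 3 + 5; 3 ⇒ 1 + 2; 5 ⇒ 4.** The C4–C5, C3–C4 and C1–C10 bonds are cut. Ring A is dissected into an alkyne (C5≡C10, with C6–C7 attached as an allyl group), a carbonyl ligand (C4) and the double bond of a three-membered ring (C1=C3 with C2). Three bonds, one ring and two stereocentres are made in one step from five-, one- and three-carbon pieces. The product already has the C4 carbonyl for later methylenation and the C5=C10 enone for building the quaternary centre. The demands are regiochemistry (allyl α to the carbonyl), chemoselectivity over the allyl double bond, and safe handling of 5.

## Other disconnections considered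

**Alternative 1:** The cut is made at C1–C2 and C2–C3 of a tricyclic intermediate: the cyclopropane CH2 is removed from A1 to leave the trans-fused allylic alcohol A2 (C1=C3 double bond, β-hydroxyl on C4, dioxolane on C7).
- **Forward step:** a zinc carbenoid (Et2Zn, CH2I2) is held by the C4 hydroxyl and delivers CH2 to the same face of C1=C3.
- **In favour:** the ring fusion at C5/C10 is set before the cyclopropane is made, and the hydroxyl face is the C14 face, so the CH2 group arrives syn to the methyl as required. On stereocontrol at C1 and C3 it is at least the equal of the chosen plan. It is the better on absolute configuration, because bicycles of this type come from a catalytic enantioselective annulation and no resolution is needed.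
- **Against:** in A1 the six-ring oxygen sits on C7, whereas the lactone needs oxygen on C8 and carbon on C7, so the functionality must be transposed. A2 needs its own redox adjustments, including a reduction to the trans ring fusion that normally favours cis. The C4 alcohol must still be oxidised and methylenated, with the same C5 epimerisation hazard as in the chosen plan (equal on that point).
- **Comparison:** structurally it builds ring A last on a secure ring B, while the chosen plan builds ring A first in one step and pays with a resolution and a protonation-controlled C5. Mechanistically a directed carbenoid transfer is more predictable than an intermolecular metal-mediated cycloaddition with an unstable alkene. In step count it is unlikely to be shorter once the C7-to-C8 transposition is included.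

**Alternative 2:** The cut removes C1–C3 and C2–C3 in both halves of the diketone A3, leading to the bis(diazoketone) A4, in which the 6-4-6 bis-butenolide core carries a vinyl group on C10 and C10' and a diazoacetyl group on C5 and C5'.
- **Forward step:** Rh2(OAc)4 (divalent rhodium) generates a carbene at C3 and at C3', and each adds to the neighbouring vinyl group, closing two cyclopentanones and two cyclopropanes.
- **In favour:** it uses the C2 symmetry in two directions, and one operation forms four rings. A3 needs only a double methylenation to reach the target, so on steps after the key step it is the better plan. The cis fusion of each cyclopropane is enforced, as in the chosen plan (equal).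
- **Against:** the cyclobutane core with its four stereocentres must be built first and carried through acylation and diazo chemistry. The face of each vinyl group that the carbene attacks decides whether C2 is syn or anti to C14, and it must be right twice. C5 and C5' are α to ketones in both A4 and A3, so the epimerisation hazard is doubled. Diazo ketones are no safer than the small-ring alkene of the chosen plan (equal on hazard).
- **Comparison:** structurally it dimerises early and doubles every later risk, whereas the chosen plan dimerises a finished monomer in the last step. Mechanistically an intramolecular carbene addition is reliable for ring closure but not for the C2/C14 relationship. In step count the short endgame is outweighed by the longer route to A4.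

**Alternative 3:** The cut is at C2–C3 of the bicyclic ketone A5, leading to the achiral bromide A6.
- **Forward step:** an engineered flavin-dependent ene-reductase transfers hydride to C1, and the enzyme-bound enolate at C3 displaces bromide (3-exo-tet).
- **In favour:** the absolute configuration at C1 and C3 is set catalytically from an achiral precursor, with no resolution; on that point it is the better plan. It runs in water at ambient temperature without cobalt carbonyl or a gaseous strained alkene, so it is also the better plan on safety. The C4 carbonyl is in place as in the chosen plan (equal).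
- **Against:** A5 has no substituent on C5 or C10 and no C5=C10 double bond. Dehydrogenation and the introduction of the C5 side chain, C14 and the C9–C8 unit are all still to come, whereas 8 already carries the allyl group and the enone. A6 is a labile allylic bromide that hydrolyses and alkylates in buffer, and the method depends on access to the engineered enzyme.
- **Comparison:** structurally it delivers the bare core and the chosen plan a substituted one. Mechanistically, hydride transfer followed by enolate alkylation is simpler than a three-component organometallic cycloaddition. In step count the saved resolution is more than offset by the extra steps from A5.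

Key step: step 3

Remark: lindenane numbering is used for all intermediates; α is the face of ring B opposite the C14 methyl group and β the face that carries it.
Remark: the cycloaddition is run without a chiral controller and should give the racemate; the single enantiomer is secured by the resolution in steps 4 and 5.
Remark: the C4 carbon comes from a CO ligand of Co2(CO)8, so no CO gas is handled.

## Route

Step 1
Reactants: 1 pent-1-en-4-yne; 2 Co2(CO)8 (dicobalt octacarbonyl)
Product: 3 hexacarbonyl(μ-η2:η2-pent-1-en-4-yne)dicobalt, Co2(CO)6(HC≡CCH2CH=CH2)
Conditions: Co2(CO)8 (1.05 equiv), pentane, 20 °C, N2, 2 h; short SiO2 plug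
Reagents that add atoms: none
Why: Alkyne complexation by ligand substitution (two CO lost, cobalt stays zerovalent); the terminal alkyne bridges the two metal atoms and the unstrained alkene does not bind.

Step 2
Reactants: 4 allyl chloride (3-chloroprop-1-ene)
Product: 5 cyclopropene
Conditions: NaN(SiMe3)2 (1.0 equiv), toluene, 110 °C, slow addition of 4; N2 sweep, gas condensed at −78 °C into CH2Cl2 and used at once as a cold ca. 1 M solution
Reagents that add atoms: none
Why: Base-induced α-elimination of HCl gives vinylcarbene, which closes to the three-membered ring (1,1-elimination and carbene cyclisation). The hindered silylamide does not add to the product, and the gas is never condensed neat or stored because it oligomerises exothermically above about −30 °C.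

Step 3
Reactants: 3 hexacarbonyl(μ-η2:η2-pent-1-en-4-yne)dicobalt; 5 cyclopropene
Product: 6 rac-3-(prop-2-en-1-yl)bicyclo[3.1.0]hex-3-en-2-one (cis-fused racemate of the (1S,5S) and (1R,5R) forms)
Conditions: 5 (3–4 equiv, cold CH2Cl2 solution), N-methylmorpholine N-oxide (7 equiv), 4 Å MS, CH2Cl2, −35 → −10 °C; air, filtration through SiO2
Reagents that add atoms: none
Why: This is an N-oxide-promoted intermolecular Pauson–Khand reaction: oxidative removal of one CO from the zerovalent-cobalt complex opens a site, the strained alkene binds and inserts into the Co–C bond at the unsubstituted alkyne carbon (C1–C10), CO migratory insertion forms C3–C4, and reductive elimination forms C4–C5. The closest known reaction type is the Pauson–Khand reaction of strained alkenes such as norbornene and of cyclopropenes, which gives bicyclo[3.1.0]hex-3-en-2-ones at low temperature. Ring A, the cyclopentenone, is closed in a [2+2+1] mode, and the three-membered ring is carried in intact and is not closed here. The new stereocentres C1 and C3 are necessarily cis because both bonds are made on the same face of one small-ring π bond; their absolute configuration is not controlled, so 6 is racemic. The step needs regioselectivity (allyl group next to the carbonyl), which the terminal alkyne secures because its substituted carbon ends up α to the carbonyl. It also needs chemoselectivity for the strained alkene over the pendant allyl double bond, which ring strain and the low temperature secure. The alkene is used in excess as a cold dilute solution because its own oligomerisation is the competing path.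

Step 4
Reactants: 6 rac-3-(prop-2-en-1-yl)bicyclo[3.1.0]hex-3-en-2-one
Product: 7 (1S,2S,5S)-2-{[(S)-N-methyl-S-phenylsulfonimidoyl]methyl}-3-(prop-2-en-1-yl)bicyclo[3.1.0]hex-3-en-2-ol (hydroxyl syn to the cyclopropane CH2)
Conditions: (S)-N,S-dimethyl-S-phenylsulfoximine (1.05 equiv), n-BuLi, THF, −78 °C; then 6, −78 °C; H2O; SiO2 chromatography to separate the two diastereomers
Reagents that add atoms: (S)-N,S-dimethyl-S-phenylsulfoximine, CN=[S@@](C)(=O)c1ccccc1
Why: Sulfoximine resolution of a ketone: 1,2-addition of the α-lithiated sulfoximine to the carbonyl of each enantiomer, anti to the cyclopropane CH2, converts the racemate into two diastereomeric β-hydroxysulfoximines that are separated on silica. The diastereomer derived from the (1S,5S) ketone is carried on; its assignment is to be confirmed by crystallography.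

Step 5
Reactants: 7 the (1S,2S,5S) β-hydroxysulfoximine
Product: 8 (1S,5S)-3-(prop-2-en-1-yl)bicyclo[3.1.0]hex-3-en-2-one
Conditions: toluene, 110 °C, 2 h; sulfoximine recovered by chromatography
Reagents that add atoms: none
Why: Thermal retro-addition of the β-hydroxysulfoximine regenerates the ketone without touching C1 and C3. Compound 8 is the key-step product in the enantiomeric form required by the target.

Step 6
Reactants: 8 (1S,5S)-3-(prop-2-en-1-yl)bicyclo[3.1.0]hex-3-en-2-one
Product: 9 (1S,4S,5R)-4-(phenylsulfanyl)-3-(prop-2-en-1-yl)bicyclo[3.1.0]hexan-2-one (PhS anti to the cyclopropane CH2; both epimers at the allyl-bearing carbon)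
Conditions: PhSH (1.1 equiv), Et3N (0.1 equiv), CH2Cl2, 0 → 20 °C, N2, dark
Reagents that add atoms: thiophenol, Sc1ccccc1
Why: Base-catalysed thia-Michael addition puts sulfur on C10 from the open face; the ionic conditions (no light, no oxygen) avoid radical thiol–ene addition to the allyl group. The new centres at C10 and C5 are lost again in steps 7 and 8, so their configuration does not matter.

Step 7
Reactants: 9 the β-phenylsulfanyl ketone
Product: 10 (1S,5R)-4-(phenylsulfanyl)-3-(prop-2-en-1-yl)bicyclo[3.1.0]hex-3-en-2-one
Conditions: N-chlorosuccinimide (1.05 equiv), CH2Cl2, 0 → 20 °C; aq NaHCO3 wash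
Reagents that add atoms: none
Why: Oxidation at sulfur (chlorosulfonium, Pummerer-type chlorination at C10) followed by loss of HCl across C5–C10 gives the vinylogous thioester. Because oxidation is localised at the sulfur-bearing carbon, the double bond can only return to C5=C10 and the C6 hydrogens of the allyl group are not involved.

Step 8
Reactants: 10 the β-phenylsulfanyl enone
Product: 11 (1S,5R)-4-methyl-3-(prop-2-en-1-yl)bicyclo[3.1.0]hex-3-en-2-one
Conditions: Me2CuLi (from MeLi, 2.2 equiv, and CuI, 1.1 equiv), Et2O, −78 → −30 °C; aq NH4Cl
Reagents that add atoms: lithium dimethylcuprate, [Li+].C[Cu-]C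
Why: Conjugate addition–elimination (the cuprate adds to the β-sulfanyl enone and thiophenolate is expelled) installs C14 on C10. The tetrasubstituted product is too hindered to take up a second methyl group at this temperature.

Step 9
Reactants: 11 (1S,5R)-4-methyl-3-(prop-2-en-1-yl)bicyclo[3.1.0]hex-3-en-2-one; 12 allylmagnesium bromide, CH2=CHCH2MgBr
Product: 14 (1S,3R,4S,5R)-4-methyl-3,4-di(prop-2-en-1-yl)bicyclo[3.1.0]hexan-2-one, via trimethylsilyl enol ether 13 (not isolated)
Conditions: 12 (1.5 equiv), CuBr·SMe2 (1.5 equiv), Me3SiCl (3 equiv), THF, −78 °C; then Bu4NF, AcOH, THF, −78 °C
Reagents that add atoms: none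
Why: Chlorosilane-accelerated conjugate addition of an allylcopper reagent creates the quaternary C10; the nucleophile enters anti to the cyclopropane CH2, so the new allyl group (C9, C8) is anti and the methyl group syn to C2. Fluoride-induced protonation of 13 at low temperature should occur on the same, less shielded face (away from the cyclopropane CH2 and the C10 methyl), which places H5 anti to C14 and the two allyl groups trans. Any C5 epimer is separated and returned to the mixture by mild base.

Step 10
Reactants: 14 the trans-diallyl ketone
Product: 15 11,12,13,15-tetranorlind-7-en-4-one (trans-fused tricyclic ketone, C7=C8; H1, H3 and H5 α, C14 and the cyclopropane CH2 β)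
Conditions: second-generation Grubbs catalyst (H2IMes)(PCy3)Cl2Ru=CHPh (3 mol %), CH2Cl2 (0.01 M), 40 °C
Reagents that add atoms: none
Why: Ring-closing olefin metathesis of the two terminal alkenes closes ring B at C7=C8 with loss of ethene. The trans relationship of the allyl groups becomes the trans 5/6 junction, and the neutral catalyst does not epimerise C5.

Step 11
Reactants: 15 11,12,13,15-tetranorlind-7-en-4-one
Product: 16 7α-bromo-8β-hydroxy-11,12,13,15-tetranorlindenan-4-one
Conditions: N-bromosuccinimide (1.1 equiv), DME–H2O (4:1), 0 °C, dark
Reagents that add atoms: N-bromosuccinimide, O=C1CCC(=O)N1Br; water, O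
Why: Bromohydrin formation under the Fürst–Plattner rule: the bromonium ion forms on the α face, away from the axial C14 methyl, and water opens it at C8 from the β face through the chair-like, anti-diaxial transition state. This places the oxygen on C8 and not on C7.

Step 12
Reactants: 16 the 7α-bromo-8β-hydroxy ketone
Product: 17 8β-hydroxy-11,12,13,15-tetranorlindenan-4-one
Conditions: (Me3Si)3SiH (1.3 equiv), AIBN (0.1 equiv), toluene, 80 °C
Reagents that add atoms: none
Why: Radical chain dehalogenation: a silyl radical abstracts bromine and the C7 radical takes hydrogen from the silane. The hydroxyl, the ketone and the cyclopropane are remote from the radical centre and unaffected.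

Step 13
Reactants: 17 the 8β-hydroxy C4 ketone
Product: 18 11,12,13-trinorlind-4(15)-en-8β-ol
Conditions: Zn, CH2Br2, TiCl4 (reagent preformed in THF at 0 °C), CH2Cl2–THF, 0 → 20 °C; aq NaHCO3
Reagents that add atoms: dibromomethane, BrCBr
Why: Takai–Lombardo methylenation: the non-basic zinc/titanium methylene reagent adds to the hindered, enolisable C4 ketone and removes its oxygen on titanium, so C5 is not epimerised and the free hydroxyl is tolerated. After this step C5 is no longer α to a carbonyl.

Step 14
Reactants: 18 the C4-methylene 8β-alcohol
Product: 19 11,12,13-trinorlind-4(15)-en-8-one
Conditions: Dess–Martin periodinane (1.3 equiv), CH2Cl2, 0 → 20 °C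
Reagents that add atoms: none
Why: Hypervalent-iodine oxidation of the secondary alcohol to the C8 ketone under near-neutral conditions that leave the vinylcyclopropane intact.

Step 15
Reactants: 19 11,12,13-trinorlind-4(15)-en-8-one; 20 ethyl pyruvate
Product: 22 ethyl 11-hydroxy-8-oxolind-4(15)-en-12-oate (epimers at C7 and C11), via lithium enolate 21 (not isolated)
Conditions: LiN(i-Pr)2 (1.1 equiv), THF, −78 °C; 20 (1.5 equiv), −78 °C; AcOH quench at −78 °C
Reagents that add atoms: none
Why: Kinetic deprotonation occurs at C7 because C9 is neopentylic, next to the quaternary C10, and the enolate adds to the ketone carbonyl of the pyruvate (directed aldol addition). The new centres at C7 and C11 are not controlled and are both removed in step 16.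

Step 16
Reactants: 22 the aldol adduct
Product: 23 linda-4(15),7(11),8-trien-12,8-olide (the monomeric dienolide, chloranthalactone A)
Conditions: p-TsOH·H2O (0.2 equiv), toluene, 80 °C, 4 Å MS
Reagents that add atoms: none
Why: Acid-catalysed dehydration of the tertiary β-hydroxy ketone (C7=C11) and enol-lactonisation of the C8 enol onto the ester (loss of ethanol) give the α-methyl-γ-ylidene butenolide with the C8=C9 double bond. Catalytic acid and moderate temperature are chosen to spare the vinylcyclopropane.

Step 17
Reactants: 23 the monomeric dienolide (two molecules)
Product: 24 the target, head-to-head dimer CNP0265879.1 (chloranthalactone F)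
Conditions: hν (high-pressure Hg lamp, Pyrex filter), degassed acetone, 20 °C
Reagents that add atoms: none
Why: Triplet [2+2] photodimerisation: the excited C8=C9 bond first joins C9 to C9' of a ground-state molecule, giving a 1,4-diradical whose centres at C8 and C8' are stabilised by oxygen and the butenolide π system, and spin inversion then closes C8–C8'. Head-to-head regiochemistry follows from that diradical, each molecule reacts on its α face away from C14, and the anti arrangement of the halves is the least crowded, so enantiopure 23 should converge on the single C2-symmetric dimer.

## Compound list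

1 | pent-1-en-4-yne | C=CCC#C | starting material
2 | Co2(CO)8, dicobalt octacarbonyl | O=C=[Co](=C=O)(=C=O)(=C=O)[Co](=C=O)(=C=O)(=C=O)=C=O | starting material
3 | hexacarbonyl(μ-η2:η2-pent-1-en-4-yne)dicobalt | C=CCC12C3[Co]1(=C=O)(=C=O)(=C=O)[Co]23(=C=O)(=C=O)=C=O | intermediate
4 | allyl chloride | C=CCCl | starting material
5 | cyclopropene | C1=CC1 | intermediate
6 | rac-3-(prop-2-en-1-yl)bicyclo[3.1.0]hex-3-en-2-one (racemate; the SMILES shows the (1S,5S) enantiomer) | C=CCC1=C[C@@H]2C[C@@H]2C1=O | intermediate
7 | (1S,2S,5S)-2-{[(S)-N-methyl-S-phenylsulfonimidoyl]methyl}-3-(prop-2-en-1-yl)bicyclo[3.1.0]hex-3-en-2-ol | C=CCC1=C[C@@H]2C[C@@H]2[C@@]1(O)C[S@](=NC)(=O)c1ccccc1 | intermediate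
8 | (1S,5S)-3-(prop-2-en-1-yl)bicyclo[3.1.0]hex-3-en-2-one | C=CCC1=C[C@@H]2C[C@@H]2C1=O | intermediate
9 | (1S,4S,5R)-4-(phenylsulfanyl)-3-(prop-2-en-1-yl)bicyclo[3.1.0]hexan-2-one (epimers at the allyl-bearing carbon) | C=CCC1[C@@H](Sc2ccccc2)[C@@H]2C[C@@H]2C1=O | intermediate
10 | (1S,5R)-4-(phenylsulfanyl)-3-(prop-2-en-1-yl)bicyclo[3.1.0]hex-3-en-2-one | C=CCC1=C(Sc2ccccc2)[C@@H]2C[C@@H]2C1=O | intermediate
11 | (1S,5R)-4-methyl-3-(prop-2-en-1-yl)bicyclo[3.1.0]hex-3-en-2-one | C=CCC1=C(C)[C@@H]2C[C@@H]2C1=O | intermediate
12 | allylmagnesium bromide | C=CC[Mg]Br | starting material
13 | (1S,4S,5R)-4-methyl-3,4-di(prop-2-en-1-yl)-2-(trimethylsilyloxy)bicyclo[3.1.0]hex-2-ene | C[Si](C)(C)OC=1[C@H]2C[C@H]2[C@@](CC=C)(C)C1CC=C | intermediate (not isolated)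
14 | (1S,3R,4S,5R)-4-methyl-3,4-di(prop-2-en-1-yl)bicyclo[3.1.0]hexan-2-one | O=C1[C@H]2C[C@H]2[C@@](CC=C)(C)[C@H]1CC=C | intermediate
15 | 11,12,13,15-tetranorlind-7-en-4-one (1α-H, 3α-H, 5α-H, 10β-CH3) | O=C1[C@H]2C[C@H]2[C@@]3(C)[C@H]1CC=CC3 | intermediate
16 | 7α-bromo-8β-hydroxy-11,12,13,15-tetranorlindenan-4-one | O=C1[C@H]2C[C@H]2[C@@]3(C)[C@H]1C[C@@H](Br)[C@H](O)C3 | intermediate
17 | 8β-hydroxy-11,12,13,15-tetranorlindenan-4-one | O=C1[C@H]2C[C@H]2[C@@]3(C)[C@H]1CC[C@H](O)C3 | intermediate
18 | 11,12,13-trinorlind-4(15)-en-8β-ol | C=C1[C@H]2C[C@H]2[C@@]3(C)[C@H]1CC[C@H](O)C3 | intermediate
19 | 11,12,13-trinorlind-4(15)-en-8-one | C=C1[C@H]2C[C@H]2[C@@]3(C)[C@H]1CCC(=O)C3 | intermediate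
20 | ethyl pyruvate | CCOC(=O)C(C)=O | starting material
21 | lithium 7(8)-enolate of 19 | C=C1[C@H]2C[C@H]2[C@@]3(C)[C@H]1CC=C(O[Li])C3 | intermediate (not isolated)
22 | ethyl 11-hydroxy-8-oxolind-4(15)-en-12-oate (epimers at C7 and C11) | C=C1[C@H]2C[C@H]2[C@@]3(C)[C@H]1CC(C(C)(O)C(=O)OCC)C(=O)C3 | intermediate
23 | linda-4(15),7(11),8-trien-12,8-olide | C=C1[C@H]2C[C@H]2[C@@]3(C)[C@H]1CC1=C(C)C(=O)OC1=C3 | intermediate
24 | head-to-head C8–C8', C9–C9' dimer of 23 (CNP0265879.1) | C=C1[C@H]2C[C@H]2[C@@]2(C)[C@H]1CC1=C(C)C(=O)O[C@]13[C@H]2[C@H]1[C@@]2(C)[C@@H]4C[C@@H]4C(=C)[C@@H]2CC2=C(C)C(=O)O[C@@]213 | target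

## Step count and least certain steps

Total step count: 17. Longest linear sequence: 16 steps (1 → 3 → 6 → 7 → 8 → 9 → 10 → 11 → 14 → 15 → 16 → 17 → 18 → 19 → 22 → 23 → 24); step 2 is a one-step branch.

**Step 3 (key step).** The small-ring alkene may be lost to its own oligomerisation faster than the cobalt complex captures it, because alkene insertion is slow at the low temperature the alkene tolerates; the strained, volatile product may also be lost on isolation. The fallback sets out from 3 and returns at 6. Compound 3 is treated under the same N-oxide conditions with ethyl cycloprop-2-ene-1-carboxylate F1, a 3-substituted cyclopropene that can be kept in solution (made from acetylene and ethyl diazoacetate with Rh2(OAc)4). Approach of cobalt anti to the ester should give racemic ethyl exo-2-oxo-3-(prop-2-en-1-yl)bicyclo[3.1.0]hex-3-ene-6-carboxylate F2. Hydrolysis (LiOH, THF–H2O, 0 °C) gives the carboxylic acid F3, which is converted into its N-acyloxypyridine-2-thione (Barton ester) F4 and decarboxylated with visible light and t-BuSH to give 6. This removes the gaseous alkene at the cost of three steps.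

**Step 9.** The allyl nucleophile may add 1,2, or not at all, at the tetrasubstituted β-carbon beside the cyclopropane. Facial selectivity in the protonation at C5 may also be insufficient, because the two faces differ only by methyl versus CH2 on C10 and by the remote cyclopropane. The fallback sets out from 11 and returns at 14. Reagent 12 alone (THF, −78 °C) adds to the C4 carbonyl anti to the cyclopropane CH2 to give (1S,5R)-4-methyl-2,3-di(prop-2-en-1-yl)bicyclo[3.1.0]hex-3-en-2-ol F5. KH and 18-crown-6 in THF then trigger an anionic oxy-Cope rearrangement that carries the allyl group suprafacially from C4 to C10 on the same face. The potassium enolate formed is protonated at −78 °C to give 14; any C5 epimer is recycled through base as in the main route.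

**Step 11.** Water may open the bromonium ion partly at C7, or the bromonium ion may form on the β face: a trans-hydrindane is less rigid than a trans-decalin, and attack at C8 from the β face is syn-axial to C14. The fallback sets out from 15 and returns at 16. The crude product of the N-bromosuccinimide reaction is closed with K2CO3 in MeOH at 0 °C (short contact, to protect C5). Both trans-bromohydrins that derive from an α-bromonium ion converge on the 7β,8β-epoxide F6 (7β,8β-epoxy-11,12,13,15-tetranorlindenan-4-one). Reopening with LiBr and AcOH in THF lets bromide attack C7 from the α face (anti-diaxial) and gives 16 as the only regioisomer.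

**Step 13.** Methylenation of the hindered ketone may be slow, and under forcing conditions C5 may epimerise to the cis-fused ketone before olefination, or the Lewis acid may damage the cyclopropyl ketone. The fallback sets out from 17 and returns at 18 by a Peterson olefination. Me3SiCH2Li premixed with CeCl3 (2.5 equiv to allow for the free hydroxyl, THF, −78 °C) adds to C4 anti to the cyclopropane CH2 without enolisation, giving 4β,8β-dihydroxy-4α-(trimethylsilylmethyl)-11,12,13,15-tetranorlindenane F7. KH in THF (0 → 20 °C) then eliminates silanolate to give 18.

**Step 17.** Head-to-tail or syn dimers may form, and prolonged irradiation may cause photoreversion or secondary photochemistry of the vinylcyclopropane. The fallback sets out from 23 and returns at 24, making the two bonds one after the other in the ground state. SmI2 (divalent samarium; THF, t-BuOH, −78 °C) reduces 23 to its radical anion, which should couple at the unhindered δ-terminus C9 and, after protonation at C8, give the 9,9'-linked bis-butenolide F8. Double deprotonation at C8 and C8' (LiN(SiMe3)2, THF, −78 °C) and oxidation of the resulting bis-enolate with I2 should then close C8–C8' by intramolecular oxidative enolate coupling to give 24.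

## Further compounds

F1 | step 3 | ethyl cycloprop-2-ene-1-carboxylate | CCOC(=O)C1C=C1
F2 | step 3 | ethyl exo-2-oxo-3-(prop-2-en-1-yl)bicyclo[3.1.0]hex-3-ene-6-carboxylate (racemate; one enantiomer drawn) | C=CCC1=C[C@@H]2[C@@H](C(=O)OCC)[C@@H]2C1=O
F3 | step 3 | exo-2-oxo-3-(prop-2-en-1-yl)bicyclo[3.1.0]hex-3-ene-6-carboxylic acid (racemate; one enantiomer drawn) | C=CCC1=C[C@@H]2[C@@H](C(=O)O)[C@@H]2C1=O
F4 | step 3 | 2-thioxopyridin-1(2H)-yl ester of F3 (Barton ester; racemate; one enantiomer drawn) | C=CCC1=C[C@@H]2[C@@H](C(=O)ON3C=CC=CC3=S)[C@@H]2C1=O
F5 | step 9 | (1S,5R)-4-methyl-2,3-di(prop-2-en-1-yl)bicyclo[3.1.0]hex-3-en-2-ol (hydroxyl syn to the cyclopropane CH2) | C=CCC1=C(C)[C@@H]2C[C@@H]2[C@@]1(O)CC=C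
F6 | step 11 | 7β,8β-epoxy-11,12,13,15-tetranorlindenan-4-one | O=C1[C@H]2C[C@H]2[C@@]3(C)[C@H]1C[C@@H]4O[C@@H]4C3
F7 | step 13 | 4β,8β-dihydroxy-4α-(trimethylsilylmethyl)-11,12,13,15-tetranorlindenane | C[Si](C)(C)C[C@]1(O)[C@H]2C[C@H]2[C@@]3(C)[C@H]1CC[C@H](O)C3
F8 | step 17 | 9,9'-linked bis-butenolide (8H,8'H; epimers at C8 and C8') | C=C1[C@H]2C[C@H]2[C@@]2(C)[C@H]1CC1=C(C)C(=O)OC1[C@H]2[C@H]1[C@@]2(C)[C@@H]3C[C@@H]3C(=C)[C@@H]2CC2=C(C)C(=O)OC21
A1 | alternative 1 | 4β-hydroxy-11,12,13,15-tetranorlindenan-7-one ethylene acetal (cyclopropyl carbinol) | O[C@H]1[C@H]2C[C@H]2[C@@]2(C)[C@H]1CC1(OCCO1)CC2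
A2 | alternative 1 | trans-fused 3a-methyl-6,6-(ethylenedioxy)-3a,4,5,6,7,7a-hexahydro-1H-inden-1-ol (hydroxyl cis to the angular methyl) | O[C@H]1C=C[C@@]2(C)[C@H]1CC1(OCCO1)CC2
A3 | alternative 2 | C4,C4'-diketone corresponding to the target (15,15'-dinor-4,4'-dioxo dimer) | O=C1[C@H]2C[C@H]2[C@@]2(C)[C@H]1CC1=C(C)C(=O)O[C@]13[C@H]2[C@H]1[C@@]2(C)[C@@H]4C[C@@H]4C(=O)[C@@H]2CC2=C(C)C(=O)O[C@@]213
A4 | alternative 2 | bis(diazomethyl ketone) of the 6-4-6 bis-butenolide core with vinyl groups on C10 and C10' | [N-]=[N+]=CC(=O)[C@@H]1CC2=C(C)C(=O)O[C@]23[C@H]([C@@]1(C)C=C)[C@H]1[C@@](C)(C=C)[C@H](C(=O)C=[N+]=[N-])CC2=C(C)C(=O)O[C@@]213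
A5 | alternative 3 | bicyclo[3.1.0]hexan-2-one, enantiomer with the ring A configuration of the target at C1 and C3 | O=C1CC[C@@H]2C[C@H]12
A6 | alternative 3 | 3-(bromomethyl)cyclopent-2-en-1-one | O=C1CCC(CBr)=C1
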